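The route rests on cutting the bond between C2 of the pyran-4-one ring and the benzylic CH2 of the 2-carboxy-4,5-dihydroxybenzyl group. The key step exploits the acidity of the C2–H bond of a 2-unsubstituted chromone, which sits next to the ring oxygen O1 and is vinylogous to the C4 carbonyl. A magnesium-chloride-assisted zinc amide base removes this proton, and the 2-chromonylzinc species is cross-coupled in the same flask with an ortho-ester benzylic bromide under palladium catalysis. One operation thus joins both halves without prior functionalisation of C2. The precursors are 5-heptyl-7-methoxychromone and methyl 2-(bromomethyl)-4,5-dimethoxybenzoate; one global demethylation then gives the target.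

Key step: step 6

Remark: the target has no stereocentre and no stereogenic double bond, so it is a single achiral compound and the route needs no stereocontrol.

Step 1
Reactants: 1 5-heptylbenzene-1,3-diol (5-heptylresorcinol)
Product: 3 1-(2-heptyl-4,6-dihydroxyphenyl)ethan-1-one, via ketiminium chloride 2 (not isolated)
Conditions: MeCN, ZnCl2, HCl (g), Et2O, 0 °C; then H2O, reflux
Reagents that add atoms: acetonitrile CC#N; water O
Why: Hoesch acylation: the ZnCl2-activated nitrilium ion should attack the resorcinol ring para to one hydroxyl and ortho to the other (C4, beside the heptyl group) and not at the more hindered C2 between the two hydroxyls, and the ketiminium salt is then hydrolysed to the methyl ketone.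

Step 2
Reactants: 3 1-(2-heptyl-4,6-dihydroxyphenyl)ethan-1-one
Product: 4 1-(2-heptyl-6-hydroxy-4-methoxyphenyl)ethan-1-one
Conditions: MeI (1.05 equiv), K2CO3 (1.1 equiv), acetone, reflux
Reagents that add atoms: iodomethane CI
Why: Williamson etherification: the 4-OH para to the acetyl group is free and the more acidic, whereas the 6-OH is held in a hydrogen bond to the ketone, so one equivalent of MeI should methylate only the para hydroxyl.

Step 3
Reactants: 4 1-(2-heptyl-6-hydroxy-4-methoxyphenyl)ethan-1-one
Product: 6 5-heptyl-7-methoxy-4H-chromen-4-one, via dimethylamino enone 5 (not isolated)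
Conditions: DMF-DMA, toluene, 100 °C; then conc. HCl, CH2Cl2, 40 °C
Reagents that add atoms: N,N-dimethylformamide dimethyl acetal COC(OC)N(C)C
Why: Enaminone route to chromones: condensation of the methyl ketone with the formamide acetal gives the β-dimethylamino enone, and acid then drives 6-endo oxa-Michael attack of the phenol and loss of dimethylamine, closing the pyranone ring with C2 left unsubstituted.

Step 4
Reactants: 7 4,5-dimethoxy-2-methylbenzoic acid
Product: 8 methyl 4,5-dimethoxy-2-methylbenzoate
Conditions: MeOH, H2SO4 (cat.), reflux
Reagents that add atoms: methanol CO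
Why: Fischer esterification masks the acidic proton, which the organozinc coupling would not tolerate, and blocks lactonisation of the free acid onto the benzylic bromide.

Step 5
Reactants: 8 methyl 4,5-dimethoxy-2-methylbenzoate
Product: 9 methyl 2-(bromomethyl)-4,5-dimethoxybenzoate
Conditions: NBS (1.05 equiv), AIBN (5 mol%), PhCF3, 80 °C
Reagents that add atoms: N-bromosuccinimide O=C1CCC(=O)N1Br
Why: Wohl–Ziegler bromination: a bromine radical abstracts hydrogen from the methyl group (benzylic and para to a methoxy group), and the low stationary Br2 concentration in a non-polar solvent should keep ionic ring bromination in check; the bromide is used promptly because it can lactonise on standing.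

Step 6
Reactants: 6 5-heptyl-7-methoxy-4H-chromen-4-one; 9 methyl 2-(bromomethyl)-4,5-dimethoxybenzoate
Product: 11 methyl 2-[(5-heptyl-7-methoxy-4-oxo-4H-chromen-2-yl)methyl]-4,5-dimethoxybenzoate, via bis(chromon-2-yl)zinc 10 (not isolated)
Conditions: TMP2Zn·2MgCl2·2LiCl (0.6 equiv), THF, −30 °C, 1 h; then 9 (1.1 equiv), Pd(dba)2 (3 mol%), P(2-furyl)3 (6 mol%), −30 °C → 25 °C
Reagents that add atoms: none
Why: Coordination of MgCl2 to the C4 carbonyl oxygen should make C2–H (next to O1 and β to the activated carbonyl) the most acidic position and block carbonyl-directed metalation at C3, so the hindered zinc amide deprotonates at C2 and gives the diorganozinc 10. Pd(0) then adds oxidatively to the benzylic C–Br bond of 9, the chromonyl group passes from zinc to palladium, and reductive elimination forms the C2–CH2 bond. The closest known reaction type is the directed zincation of chromones followed by Negishi cross-coupling, here with an sp3 benzylic bromide as the electrophile. No ring is closed and no stereocentre is formed. The step needs metalation at C2 and not at C3, C8 or the benzylic CH2 of the heptyl chain, which the Lewis acid, the low temperature and the mild zinc base should secure. It also needs the methyl ester and the enone to survive, which the low polarity of the C–Zn bond allows.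

Step 7
Reactants: 11 methyl 2-[(5-heptyl-7-methoxy-4-oxo-4H-chromen-2-yl)methyl]-4,5-dimethoxybenzoate
Product: 12 2-[(5-heptyl-7-hydroxy-4-oxo-4H-chromen-2-yl)methyl]-4,5-dihydroxybenzoic acid
Conditions: BBr3 (10 equiv), CH2Cl2, −78 °C → 25 °C; then H2O, 0 °C
Reagents that add atoms: none
Why: BBr3 dealkylation: Lewis acid complexation followed by SN2 attack of bromide on each O-methyl group should remove the three aryl methyl ethers and, by alkyl–oxygen cleavage, the methyl ester, and water then hydrolyses the borates, while the chromone and the benzylic CH2 are inert.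

Compound list
1 | 5-heptylbenzene-1,3-diol (5-heptylresorcinol) | CCCCCCCc1cc(O)cc(O)c1 | starting material
2 | 1-(2-heptyl-4,6-dihydroxyphenyl)ethan-1-iminium chloride | CCCCCCCc1cc(O)cc(O)c1C(C)=[NH2+].[Cl-] | intermediate
3 | 1-(2-heptyl-4,6-dihydroxyphenyl)ethan-1-one | CCCCCCCc1cc(O)cc(O)c1C(C)=O | intermediate
4 | 1-(2-heptyl-6-hydroxy-4-methoxyphenyl)ethan-1-one | CCCCCCCc1cc(OC)cc(O)c1C(C)=O | intermediate
5 | (E)-3-(dimethylamino)-1-(2-heptyl-6-hydroxy-4-methoxyphenyl)prop-2-en-1-one | CCCCCCCc1cc(OC)cc(O)c1C(=O)/C=C/N(C)C | intermediate
6 | 5-heptyl-7-methoxy-4H-chromen-4-one | CCCCCCCc1cc(OC)cc2occc(=O)c12 | intermediate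
7 | 4,5-dimethoxy-2-methylbenzoic acid | Cc1cc(OC)c(OC)cc1C(=O)O | starting material
8 | methyl 4,5-dimethoxy-2-methylbenzoate | Cc1cc(OC)c(OC)cc1C(=O)OC | intermediate
9 | methyl 2-(bromomethyl)-4,5-dimethoxybenzoate | BrCc1cc(OC)c(OC)cc1C(=O)OC | intermediate
10 | bis(5-heptyl-7-methoxy-4-oxo-4H-chromen-2-yl)zinc | CCCCCCCc1cc(OC)cc2oc([Zn]c3cc(=O)c4c(CCCCCCC)cc(OC)cc4o3)cc(=O)c12 | intermediate
11 | methyl 2-[(5-heptyl-7-methoxy-4-oxo-4H-chromen-2-yl)methyl]-4,5-dimethoxybenzoate | CCCCCCCc1cc(OC)cc2oc(Cc3cc(OC)c(OC)cc3C(=O)OC)cc(=O)c12 | intermediate
12 | 2-[(5-heptyl-7-hydroxy-4-oxo-4H-chromen-2-yl)methyl]-4,5-dihydroxybenzoic acid | CCCCCCCc1cc(O)cc2oc(Cc3cc(O)c(O)cc3C(=O)O)cc(=O)c12 | target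

Total step count: 7
Longest linear sequence: 5 steps (steps 1, 2, 3, 6, 7)

Steps most likely to fail

Step 6. The metalation may go to C3 or C8 instead of C2, or transmetalation may be slow enough that the benzylic bromide homocouples or lactonises first. The fallback inverts the polarity of the union and sets out from 4 and 9. Treatment of 4 with CS2 and KOtBu in THF, followed by acidification, should give 5-heptyl-4-hydroxy-7-methoxy-2H-chromene-2-thione F1. S-Methylation (MeI, K2CO3, acetone) should then give 5-heptyl-7-methoxy-2-(methylsulfanyl)-4H-chromen-4-one F2. Zinc dust and LiCl in THF should convert 9 into [4,5-dimethoxy-2-(methoxycarbonyl)benzyl]zinc bromide F3. Pd(OAc)2/SPhos-catalysed cross-coupling of the vinylogous thioester F2 with F3 (C–S activation, Negishi type) should form the same C2–CH2 bond and come back to the route at 11.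

Step 7. Cleavage of the methyl ester may lag behind ether cleavage, and long exposure to the Lewis acid may degrade the catechol acid. The fallback separates the two events and sets out from 11. Mild saponification (LiOH, THF/H2O, 25 °C, then dilute HCl) should give 2-[(5-heptyl-7-methoxy-4-oxo-4H-chromen-2-yl)methyl]-4,5-dimethoxybenzoic acid F4 by acyl–oxygen cleavage. BBr3 in CH2Cl2 then has only the three aryl methyl ethers to remove and should come back to the route at 12.

Step 1. The electrophile may attack between the two hydroxyls, or O-imidate formation may lower conversion. The fallback acylates the bis-ether instead and sets out from 1. Double methylation (MeI, K2CO3, acetone) should give 1-heptyl-3,5-dimethoxybenzene F5. Friedel–Crafts acetylation (AcCl, AlCl3, CH2Cl2, 0 °C), directed para to one methoxy group and away from the crowded position between both, should give 1-(2-heptyl-4,6-dimethoxyphenyl)ethan-1-one F6. BCl3 (CH2Cl2, −78 → 0 °C) should then remove only the methyl ether ortho to the ketone through chelation. This comes back to the route at 4 and bypasses step 2.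

Further compounds
F1 | step 6 | 5-heptyl-4-hydroxy-7-methoxy-2H-chromene-2-thione | CCCCCCCc1cc(OC)cc2oc(=S)cc(O)c12
F2 | step 6 | 5-heptyl-7-methoxy-2-(methylsulfanyl)-4H-chromen-4-one | CCCCCCCc1cc(OC)cc2oc(SC)cc(=O)c12
F3 | step 6 | [4,5-dimethoxy-2-(methoxycarbonyl)benzyl]zinc bromide | COC(=O)c1cc(OC)c(OC)cc1C[Zn]Br
F4 | step 7 | 2-[(5-heptyl-7-methoxy-4-oxo-4H-chromen-2-yl)methyl]-4,5-dimethoxybenzoic acid | CCCCCCCc1cc(OC)cc2oc(Cc3cc(OC)c(OC)cc3C(=O)O)cc(=O)c12
F5 | step 1 | 1-heptyl-3,5-dimethoxybenzene | CCCCCCCc1cc(OC)cc(OC)c1
F6 | step 1 | 1-(2-heptyl-4,6-dimethoxyphenyl)ethan-1-one | CCCCCCCc1cc(OC)cc(OC)c1C(C)=O
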